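The route rests on cutting the O1–C2 bond of the 3,4-dihydro-2H-pyran ring (O1, C2–Me, C3–CH2OH, C4–CH2CO2R, C5–CO2Me, C6=). That ring is the vinylogous carbonate formed when the C5/C6 formyl-ester enol adds through oxygen to C2 of a 2-ethylidene enal, the two units being held 1,5 by C4. One operation, Pd(0) removal of three allyl groups, releases the enol next to the enal. Reversible 6-endo oxa-Michael closure then sets C2 and C3 trans,trans to the single stereocentre C4, which comes from an iminium-catalysed malonate addition. The precursor is the open enol-dialdehyde carrying the hydroxytyrosyl ester, stored as its tris-allyl ether.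

Key step: step 12

Remark: no error was found in the precursor and product structures. The open precursor 22 is drawn as its hydrogen-bonded (Z)-enol and closes through the (E)-enol(ate) reached by tautomerism. The E labels on the allyloxymethylidene and ethylidene groups denote the expected major isomers; both geometries converge in step 12.

Step 1
Reactants: 1 but-3-en-1-ol
Product: 2 1-[(but-3-en-1-yloxy)methyl]-4-methoxybenzene
Conditions: NaH, PMBCl, Bu4NI (cat.), THF, 0 °C → rt
Reagents that add atoms: 4-methoxybenzyl chloride COc1ccc(CCl)cc1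
Why: Williamson ether synthesis; the primary alkoxide displaces the benzylic chloride, giving an ether that should survive acid, base and hot chloride yet leave selectively with DDQ.

Step 2
Reactants: 2 1-[(but-3-en-1-yloxy)methyl]-4-methoxybenzene; 3 (E)-but-2-enal (crotonaldehyde)
Product: 4 (2E)-5-[(4-methoxybenzyl)oxy]pent-2-enal
Conditions: Hoveyda–Grubbs II catalyst (3 mol%), 3 (5 equiv), CH2Cl2, 40 °C
Reagents that add atoms: none
Why: Olefin cross-metathesis of a terminal alkene with an excess of the electron-poor partner should favour the cross product and the conjugated (E)-enal.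

Step 3
Reactants: 4 (2E)-5-[(4-methoxybenzyl)oxy]pent-2-enal; 5 dimethyl malonate
Product: 7 dimethyl 2-[(3S)-5,5-dimethoxy-1-[(4-methoxybenzyl)oxy]pentan-3-yl]propanedioate, via aldehyde adduct 6 (not isolated)
Conditions: (R)-α,α-bis[3,5-bis(trifluoromethyl)phenyl]prolinol TMS ether (10 mol%), EtOH, 0 °C; evaporate; HC(OMe)3, p-TsOH (cat.), MeOH, rt
Reagents that add atoms: trimethyl orthoformate COC(OC)OC; methanol CO
Why: Iminium-catalysed Michael addition: the CAr2OTMS group of the (R)-catalyst screens one face of the (E),s-trans iminium ion, so malonate adds to the open Si face of the β-carbon and sets the (3S) centre (the future C4); acetalisation in the same pot removes the aldehyde whose enol could expel malonate again.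

Step 4
Reactants: 7 dimethyl 2-[(3S)-5,5-dimethoxy-1-[(4-methoxybenzyl)oxy]pentan-3-yl]propanedioate
Product: 8 methyl (3S)-5,5-dimethoxy-3-{2-[(4-methoxybenzyl)oxy]ethyl}pentanoate
Conditions: LiCl, H2O, DMSO, 150 °C
Reagents that add atoms: none
Why: Krapcho dealkoxycarbonylation: chloride demethylates one geminal ester and the carboxylate loses CO2 under neutral conditions that should leave the acetal, the PMB ether and the non-enolisable stereocentre alone.

Step 5
Reactants: 8 methyl (3S)-5,5-dimethoxy-3-{2-[(4-methoxybenzyl)oxy]ethyl}pentanoate; 9 methyl formate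
Product: 11 methyl (2E,3S)-5,5-dimethoxy-3-{2-[(4-methoxybenzyl)oxy]ethyl}-2-[(prop-2-en-1-yloxy)methylidene]pentanoate, via lithium formyl-ester enolate 10 (not isolated)
Conditions: LDA, THF, −78 °C; HCO2Me, −78 → 0 °C; then allyl bromide, DMPU, rt
Reagents that add atoms: allyl bromide C=CCBr
Why: Crossed Claisen condensation (ester formylation) followed by O-alkylation of the ambident formyl-ester enolate, which in a dipolar medium should react at the unhindered formyl oxygen because C-attack would build a quaternary carbon; the resulting β-allyloxyacrylate masks the enol against base, mild acid and oxidants.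

Step 6
Reactants: 11 methyl (2E,3S)-5,5-dimethoxy-3-{2-[(4-methoxybenzyl)oxy]ethyl}-2-[(prop-2-en-1-yloxy)methylidene]pentanoate
Product: 12 methyl (2E,3S)-3-(2-hydroxyethyl)-5,5-dimethoxy-2-[(prop-2-en-1-yloxy)methylidene]pentanoate
Conditions: DDQ, CH2Cl2/pH 7 buffer, 0 °C
Reagents that add atoms: none
Why: Oxidative PMB-ether cleavage through the benzylic cation; the electron-poor enol ether, the terminal alkene and, in buffer, the acetal should be inert, and 12 is carried on at once so that the free alcohol cannot close onto the acrylate.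

Step 7
Reactants: 12 methyl (2E,3S)-3-(2-hydroxyethyl)-5,5-dimethoxy-2-[(prop-2-en-1-yloxy)methylidene]pentanoate
Product: 13 (3R,4E)-3-(2,2-dimethoxyethyl)-4-(methoxycarbonyl)-5-(prop-2-en-1-yloxy)pent-4-enoic acid
Conditions: TEMPO (cat.), NaOCl (cat.), NaClO2, MeCN/phosphate buffer pH 6.7, 35 °C
Reagents that add atoms: sodium chlorite [Na+].[O-]Cl=O
Why: TEMPO-mediated oxidation with chlorite as terminal oxidant takes the primary alcohol through the aldehyde hydrate to the acid near pH 7, where the dimethyl acetal should hold.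

Step 8
Reactants: 14 hydroxytyrosol
Product: 15 2-[3,4-bis(prop-2-en-1-yloxy)phenyl]ethan-1-ol
Conditions: allyl bromide (2.2 equiv), K2CO3, acetone, reflux
Reagents that add atoms: allyl bromide C=CCBr
Why: Phenol-selective Williamson etherification: carbonate deprotonates only the two phenols, so the primary alcohol stays free for step 9.

Step 9
Reactants: 13 (3R,4E)-3-(2,2-dimethoxyethyl)-4-(methoxycarbonyl)-5-(prop-2-en-1-yloxy)pent-4-enoic acid; 15 2-[3,4-bis(prop-2-en-1-yloxy)phenyl]ethan-1-ol
Product: 16 5-{2-[3,4-bis(prop-2-en-1-yloxy)phenyl]ethyl} 1-methyl (2E,3R)-3-(2,2-dimethoxyethyl)-2-[(prop-2-en-1-yloxy)methylidene]pentanedioate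
Conditions: DCC, DMAP (cat.), CH2Cl2, 0 °C → rt
Reagents that add atoms: none
Why: Steglich esterification through the O-acylisourea and acylpyridinium ion; neither partner carries another nucleophile or a group that these neutral conditions should touch.

Step 10
Reactants: 16 5-{2-[3,4-bis(prop-2-en-1-yloxy)phenyl]ethyl} 1-methyl (2E,3R)-3-(2,2-dimethoxyethyl)-2-[(prop-2-en-1-yloxy)methylidene]pentanedioate
Product: 17 5-{2-[3,4-bis(prop-2-en-1-yloxy)phenyl]ethyl} 1-methyl (2E,3R)-3-(2-oxoethyl)-2-[(prop-2-en-1-yloxy)methylidene]pentanedioate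
Conditions: p-TsOH·H2O (cat.), acetone/H2O, rt
Reagents that add atoms: water O
Why: Acid-catalysed acetal hydrolysis; the β-allyloxyacrylate is a vinylogous carbonate whose C-protonation is slow, so only the dimethyl acetal should open.

Step 11
Reactants: 17 5-{2-[3,4-bis(prop-2-en-1-yloxy)phenyl]ethyl} 1-methyl (2E,3R)-3-(2-oxoethyl)-2-[(prop-2-en-1-yloxy)methylidene]pentanedioate; 18 1,1-dimethoxyethane
Product: 21 methyl (2E,3S,4E)-3-{2-[2-[3,4-bis(prop-2-en-1-yloxy)phenyl]ethoxy]-2-oxoethyl}-4-formyl-2-[(prop-2-en-1-yloxy)methylidene]hex-4-enoate, via silyl enol ether 19 (not isolated), via β-methoxy aldehyde 20 (not isolated)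
Conditions: 18 (2 equiv), i-Pr2NEt, TMSOTf, CH2Cl2, −78 → 0 °C; then DBU, rt
Reagents that add atoms: none
Why: Soft enolisation of the only aldehyde to its silyl enol ether, Mukaiyama-type addition to the oxocarbenium ion from 18 and E1cB loss of methanol amount to a directed aldol condensation that avoids acetaldehyde self-condensation and should give the more stable (E)-2-ethylidene enal; C4 has no acidifying neighbour and is not touched.

Step 12
Reactants: 21 methyl (2E,3S,4E)-3-{2-[2-[3,4-bis(prop-2-en-1-yloxy)phenyl]ethoxy]-2-oxoethyl}-4-formyl-2-[(prop-2-en-1-yloxy)methylidene]hex-4-enoate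
Product: 23 methyl (2R,3S,4S)-4-{2-[2-(3,4-dihydroxyphenyl)ethoxy]-2-oxoethyl}-3-formyl-2-methyl-3,4-dihydro-2H-pyran-5-carboxylate, via open enol-dialdehyde 22 (not isolated)
Conditions: Pd(PPh3)4 (5 mol%), TolSO2Na (3.6 equiv), degassed THF/phosphate buffer (pH 7), rt, Ar, until the isomer composition is constant
Reagents that add atoms: none
Why: Pd(0) ionises the two aryl allyl ethers and the allyl vinylogous carbonate (Tsuji–Trost deallylation), sulfinate traps the π-allyl cation, and the freed formyl-ester enol(ate) of 22 adds through oxygen to C2, the β-carbon of the ethylidene enal, after which the C3 enol(ate) is protonated. The closest known reaction type is the intramolecular oxa-Michael addition of a 1,3-dicarbonyl enol to an enal, the closure that secoiridoid aglycones undergo once their enol is set free. The one ring closes in the 6-endo-trig mode (O1 to C2, with C2=C3 inside the new ring). C2 and C3 are both formed reversibly, by retro-oxa-Michael (E1cB from the C3 enolate) and by enolisation of the C3 aldehyde, so the fixed C4 centre should select the isomer with methyl, formyl and the acetate arm mutually trans and pseudo-equatorial on the half-chair. The step needs O- over C-attack and 1,4- over 1,2-addition: C-attack would give a cyclobutane, and the lactol from addition to the C3 carbonyl re-opens and drains into 23, whose vinylogous-carbonate conjugation makes it the sink. Near-neutral buffer keeps the catechol protonated and leaves C4 untouched.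

Step 13
Reactants: 23 methyl (2R,3S,4S)-4-{2-[2-(3,4-dihydroxyphenyl)ethoxy]-2-oxoethyl}-3-formyl-2-methyl-3,4-dihydro-2H-pyran-5-carboxylate
Product: 24 methyl (2R,3R,4S)-4-{2-[2-(3,4-dihydroxyphenyl)ethoxy]-2-oxoethyl}-3-(hydroxymethyl)-2-methyl-3,4-dihydro-2H-pyran-5-carboxylate
Conditions: NaBH4, MeOH/THF, −40 °C; AcOH quench
Reagents that add atoms: none
Why: Chemoselective borohydride reduction of the aldehyde beside two esters and the vinylogous carbonate; low temperature and an acidic quench should prevent epimerisation at C3, retro-Michael opening and lactonisation of the new alcohol.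

Compound list
1 | but-3-en-1-ol | C=CCCO | starting material
2 | 1-[(but-3-en-1-yloxy)methyl]-4-methoxybenzene | C=CCCOCc1ccc(OC)cc1 | intermediate
3 | (E)-but-2-enal (crotonaldehyde) | C/C=C/C=O | starting material
4 | (2E)-5-[(4-methoxybenzyl)oxy]pent-2-enal | O=C/C=C/CCOCc1ccc(OC)cc1 | intermediate
5 | dimethyl malonate | COC(=O)CC(=O)OC | starting material
6 | dimethyl 2-[(3S)-1-[(4-methoxybenzyl)oxy]-5-oxopentan-3-yl]propanedioate (not isolated) | O=CC[C@@H](C(C(=O)OC)C(=O)OC)CCOCc1ccc(OC)cc1 | intermediate
7 | dimethyl 2-[(3S)-5,5-dimethoxy-1-[(4-methoxybenzyl)oxy]pentan-3-yl]propanedioate | COC(OC)C[C@@H](C(C(=O)OC)C(=O)OC)CCOCc1ccc(OC)cc1 | intermediate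
8 | methyl (3S)-5,5-dimethoxy-3-{2-[(4-methoxybenzyl)oxy]ethyl}pentanoate | COC(OC)C[C@@H](CC(=O)OC)CCOCc1ccc(OC)cc1 | intermediate
9 | methyl formate | COC=O | starting material
10 | methyl (3S)-2-(hydroxymethylidene)-5,5-dimethoxy-3-{2-[(4-methoxybenzyl)oxy]ethyl}pentanoate, present as its lithium enolate and drawn as the enol (not isolated) | COC(OC)C[C@@H](C(=CO)C(=O)OC)CCOCc1ccc(OC)cc1 | intermediate
11 | methyl (2E,3S)-5,5-dimethoxy-3-{2-[(4-methoxybenzyl)oxy]ethyl}-2-[(prop-2-en-1-yloxy)methylidene]pentanoate | COC(OC)C[C@@H](/C(=C\OCC=C)C(=O)OC)CCOCc1ccc(OC)cc1 | intermediate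
12 | methyl (2E,3S)-3-(2-hydroxyethyl)-5,5-dimethoxy-2-[(prop-2-en-1-yloxy)methylidene]pentanoate | COC(OC)C[C@@H](/C(=C\OCC=C)C(=O)OC)CCO | intermediate
13 | (3R,4E)-3-(2,2-dimethoxyethyl)-4-(methoxycarbonyl)-5-(prop-2-en-1-yloxy)pent-4-enoic acid | COC(OC)C[C@@H](/C(=C\OCC=C)C(=O)OC)CC(=O)O | intermediate
14 | hydroxytyrosol, 4-(2-hydroxyethyl)benzene-1,2-diol | OCCc1ccc(O)c(O)c1 | starting material
15 | 2-[3,4-bis(prop-2-en-1-yloxy)phenyl]ethan-1-ol | OCCc1ccc(OCC=C)c(OCC=C)c1 | intermediate
16 | 5-{2-[3,4-bis(prop-2-en-1-yloxy)phenyl]ethyl} 1-methyl (2E,3R)-3-(2,2-dimethoxyethyl)-2-[(prop-2-en-1-yloxy)methylidene]pentanedioate | COC(OC)C[C@@H](/C(=C\OCC=C)C(=O)OC)CC(=O)OCCc1ccc(OCC=C)c(OCC=C)c1 | intermediate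
17 | 5-{2-[3,4-bis(prop-2-en-1-yloxy)phenyl]ethyl} 1-methyl (2E,3R)-3-(2-oxoethyl)-2-[(prop-2-en-1-yloxy)methylidene]pentanedioate | O=CC[C@@H](/C(=C\OCC=C)C(=O)OC)CC(=O)OCCc1ccc(OCC=C)c(OCC=C)c1 | intermediate
18 | 1,1-dimethoxyethane (acetaldehyde dimethyl acetal) | CC(OC)OC | starting material
19 | 5-{2-[3,4-bis(prop-2-en-1-yloxy)phenyl]ethyl} 1-methyl (2E,3S)-2-[(prop-2-en-1-yloxy)methylidene]-3-[2-(trimethylsilyloxy)ethenyl]pentanedioate, E/Z mixture at the silyl enol ether (not isolated) | C[Si](C)(C)OC=C[C@@H](/C(=C\OCC=C)C(=O)OC)CC(=O)OCCc1ccc(OCC=C)c(OCC=C)c1 | intermediate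
20 | 5-{2-[3,4-bis(prop-2-en-1-yloxy)phenyl]ethyl} 1-methyl (2E,3S)-3-(3-methoxy-1-oxobutan-2-yl)-2-[(prop-2-en-1-yloxy)methylidene]pentanedioate, mixture at the two new side-chain centres (not isolated) | COC(C)C(C=O)[C@@H](/C(=C\OCC=C)C(=O)OC)CC(=O)OCCc1ccc(OCC=C)c(OCC=C)c1 | intermediate
21 | methyl (2E,3S,4E)-3-{2-[2-[3,4-bis(prop-2-en-1-yloxy)phenyl]ethoxy]-2-oxoethyl}-4-formyl-2-[(prop-2-en-1-yloxy)methylidene]hex-4-enoate | C/C=C(/C=O)[C@@H](/C(=C\OCC=C)C(=O)OC)CC(=O)OCCc1ccc(OCC=C)c(OCC=C)c1 | intermediate
22 | methyl (2Z,3S,4E)-3-{2-[2-(3,4-dihydroxyphenyl)ethoxy]-2-oxoethyl}-4-formyl-2-(hydroxymethylidene)hex-4-enoate, the open enol-dialdehyde (not isolated) | C/C=C(/C=O)[C@@H](/C(=C/O)C(=O)OC)CC(=O)OCCc1ccc(O)c(O)c1 | intermediate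
23 | methyl (2R,3S,4S)-4-{2-[2-(3,4-dihydroxyphenyl)ethoxy]-2-oxoethyl}-3-formyl-2-methyl-3,4-dihydro-2H-pyran-5-carboxylate | COC(=O)C1=CO[C@H](C)[C@@H](C=O)[C@@H]1CC(=O)OCCc1ccc(O)c(O)c1 | intermediate
24 | methyl (2R,3R,4S)-4-{2-[2-(3,4-dihydroxyphenyl)ethoxy]-2-oxoethyl}-3-(hydroxymethyl)-2-methyl-3,4-dihydro-2H-pyran-5-carboxylate | COC(=O)C1=CO[C@H](C)[C@@H](CO)[C@@H]1CC(=O)OCCc1ccc(O)c(O)c1 | target

Total step count: 13. Longest linear sequence: 12 steps (steps 1–7 and 9–13, from but-3-en-1-ol); step 8 is a one-step side branch from hydroxytyrosol.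

Steps most likely to fail

Step 12. The π-allyl cation may be transferred to the carbon of the freshly liberated enolate instead of to sulfinate, or deallylation may stall before the enol is free. Equilibration may also stop short, leaving C2/C3 isomers or the lactol, and a medium that turns too basic could oxidise the catechol or fragment the C4–C5 bond by retro-Michael reaction. The fallback changes the unmasking from ionisation to isomerisation–hydrolysis and sets out from 21. A hydrogen-activated cationic iridium(I) catalyst, [Ir(cod)(PMePh2)2]PF6 in THF at rt, should move all three allyl double bonds into conjugation with oxygen and give methyl (2E,3S,4E)-3-{2-[2-[3,4-bis(prop-1-en-1-yloxy)phenyl]ethoxy]-2-oxoethyl}-4-formyl-2-[(prop-1-en-1-yloxy)methylidene]hex-4-enoate F1. Dilute aqueous HCl in acetone should then hydrolyse the three propenyl enol ethers without any metal or allyl electrophile present, releasing 22. On buffering to pH 7 this closes and equilibrates as in the main route, so the fallback comes back at 23.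

Step 11. The silyl-activated aldehyde may act as electrophile toward its own enol ether (self-aldol), a second addition may follow, or ester silylation may compete. The fallback never frees the aldehyde and sets out from 16. TMSOTf/i-Pr2NEt should eliminate methanol from the dimethyl acetal to give the methyl enol ether 5-{2-[3,4-bis(prop-2-en-1-yloxy)phenyl]ethyl} 1-methyl (2E,3S)-3-(2-methoxyethenyl)-2-[(prop-2-en-1-yloxy)methylidene]pentanedioate F2. A BF3·OEt2-catalysed Müller–Cunradi–Pieroh addition of F2 to 18 at −40 °C should give the trimethoxy adduct 5-{2-[3,4-bis(prop-2-en-1-yloxy)phenyl]ethyl} 1-methyl (2E,3S)-2-[(prop-2-en-1-yloxy)methylidene]-3-(1,1,3-trimethoxybutan-2-yl)pentanedioate F3, in which no enolisable aldehyde ever coexists with a Lewis acid. Mild aqueous acid converts F3 into 20, and DBU then gives 21, where the route is rejoined.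

Step 5. The ambident enolate may be allylated on carbon, giving a quaternary α-allyl formyl ester that is prone to deformylation, instead of on oxygen. The fallback fixes the regiochemistry by mechanism and sets out from 10. Quenching the enolate with TsCl (N-methylimidazole, Et3N) can only sulfonylate oxygen and should give the enol tosylate methyl (3S)-5,5-dimethoxy-3-{2-[(4-methoxybenzyl)oxy]ethyl}-2-{[(4-methylbenzenesulfonyl)oxy]methylidene}pentanoate F4. Addition–elimination with allyl alcohol and Cs2CO3 in THF at 0 °C then replaces tosylate by allyloxy at the β-carbon and comes back at 11.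

Further compounds
F1 | step 12 | methyl (2E,3S,4E)-3-{2-[2-[3,4-bis(prop-1-en-1-yloxy)phenyl]ethoxy]-2-oxoethyl}-4-formyl-2-[(prop-1-en-1-yloxy)methylidene]hex-4-enoate | C/C=C(/C=O)[C@@H](/C(=C\OC=CC)C(=O)OC)CC(=O)OCCc1ccc(OC=CC)c(OC=CC)c1
F2 | step 11 | 5-{2-[3,4-bis(prop-2-en-1-yloxy)phenyl]ethyl} 1-methyl (2E,3S)-3-(2-methoxyethenyl)-2-[(prop-2-en-1-yloxy)methylidene]pentanedioate | COC=C[C@@H](/C(=C\OCC=C)C(=O)OC)CC(=O)OCCc1ccc(OCC=C)c(OCC=C)c1
F3 | step 11 | 5-{2-[3,4-bis(prop-2-en-1-yloxy)phenyl]ethyl} 1-methyl (2E,3S)-2-[(prop-2-en-1-yloxy)methylidene]-3-(1,1,3-trimethoxybutan-2-yl)pentanedioate | COC(C)C(C(OC)OC)[C@@H](/C(=C\OCC=C)C(=O)OC)CC(=O)OCCc1ccc(OCC=C)c(OCC=C)c1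
F4 | step 5 | methyl (3S)-5,5-dimethoxy-3-{2-[(4-methoxybenzyl)oxy]ethyl}-2-{[(4-methylbenzenesulfonyl)oxy]methylidene}pentanoate | COC(OC)C[C@@H](C(=COS(=O)(=O)c1ccc(C)cc1)C(=O)OC)CCOCc1ccc(OC)cc1
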